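Late in the winter run target still climbs, but slowly: 37.7% at 2.00 h, then 41.5% at 3.00 h. The midnight run, with less free catalyst, stays close to a straight line up to its last reading.

| setting | midnight | winter | north-east | north-west | north | south | west |
|---|---|---|---|---|---|---|---|
| starting material | 0.051 M | 0.051 M | 0.051 M | 0.051 M | 0.051 M | 0.051 M | 0.051 M |
| coupling partner | 0.0484 M | 0.0484 M | 0.0484 M | 0.0484 M | 0.0484 M | 0.0484 M | 0.0484 M |
| free catalyst | 0.022 mM | 0.64 mM | 0.040 mM | 0.080 mM | 0.20 mM | 0.40 mM | 0.80 mM |
| remark | run made earlier | run made earlier |  |  |  |  |  |
| time |  |  | 4.0 h | 4.0 h | 4.0 h | 4.0 h | 4.0 h |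

| midnight: time / h | midnight: target / % | winter: time / h | winter: target / % |
|---|---|---|---|
| 0.417 | 0.8 | 0.250 | 10.0 |
| 0.833 | 1.1 | 0.333 | 12.4 |
| 1.33 | 2.4 | 0.500 | 17.0 |
| 1.50 | 2.0 | 0.833 | 24.6 |
| 2.00 | 2.6 | 1.33 | 32.1 |
| 2.50 | 3.1 | 2.00 | 37.7 |
| 3.00 | 3.9 | 3.00 | 41.5 |

(readings scatter by 0.3 percentage points)

- "hardly changes" means that all values lie within two and a half points (for a concentration: within two and a half percent of the largest)

- amount of target at the end, in percent of the starting material charged for north-east, north-west, north, south, west, in this order
- how the row runs (rises all the way / rises, then falls / falls all the way / hardly changes / falls, then rises)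

Divide the winter start rate by the midnight rate and time drops out. The ratio reads 30.8 for 29.1 times the c(free catalyst), so you may take the early rate as first order in free catalyst.

My reckoning of the row then rests on two times. One is the run, 4.0 h. The other is the fill time: how long the winter start rate takes to make the last winter reading. It reads 1.04 h in the winter run and, with that first order, goes as one over c(free catalyst): 16.6 h for north-east and 0.830 h for west. Run time over fill time is 0.241 for north-east and 4.82 for west; call it the fill number. Below one, my reckoning stays on the straight line, which gives north-east 10.0%. Well above one, it puts west near the last winter reading.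

The forecast gave 9%, 16.5%, 31%, 40% and 43.5%, rises all the way, from a ceiling “approached at a rate proportional to catalyst”. Its north-east value lies below mine, its west value above the last winter reading.

The flasks end at 8.25%, 14.5%, 26.5%, 37.1% and 46.9%: rises all the way.

    2 free catalyst → spent catalyst (k = 251 L mol⁻¹ h⁻¹)
    starting material + target → side product (k = 2.26 L mol⁻¹ h⁻¹)
    starting material + coupling partner + free catalyst ⇌ target + free catalyst, rate k3*[starting material]*[coupling partner]*[free catalyst] forward; the back reaction follows from the equilibrium constant (K = 613 L mol⁻¹, k = 15500 L² mol⁻² h⁻¹)

North-east, with fill number 0.241, ended at 8.25%, and at 1.20 h its spent catalyst was 2.35% of the catalyst. West, with fill number 4.82, held more spent catalyst at that same time, 32.5% of the catalyst, and it ended at 46.9% with 36% of its starting material still there.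

The runs are calculated from invented constants, noise included.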